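Count the target in percent of the charge, not in molar, so that runs of different strength stand on one axis.

| flask | starting material | remark | time |
|---|---|---|---|
| Tuesday's | 0.051 M | run made earlier |  |
| Monday's | 0.41 M | run made earlier |  |
| maple | 0.040 M |  | 8.0 min |
| cedar | 0.080 M |  | 8.0 min |
| alder | 0.15 M |  | 8.0 min |
| oak | 0.30 M |  | 8.0 min |

| run | time / min | target / % | starting material / % |
|---|---|---|---|
| Tuesday's | 0.250 | 21 | 58 |
| Tuesday's | 0.833 | 45 | 18 |
| Tuesday's | 1.33 | 52 | 7 |
| Tuesday's | 2.00 | 55 | 0 |
| Tuesday's | 3.00 | 52 | 0 |
| Tuesday's | 4.00 | 56 | 0 |
| Monday's | 0.667 | 40 | 26 |
| Monday's | 1.33 | 47 | 5 |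
| Monday's | 2.00 | 46 | 0 |
| Monday's | 2.50 | 51 | 3 |
| Monday's | 3.00 | 47 | 0 |
| Monday's | 4.00 | 47 | 0 |

(scatter of a reading: 2 percentage points)

- "hardly changes" means that all values lie within two and a half points (for a concentration: within two and a half percent of the largest)

1. amount of target at the end, in percent of the starting material charged for maple, cedar, alder, oak, in this order
2. the shape of the row from first to last (falls, then rises / hardly changes / rises all the way / falls all the way / rises, then falls)

There are two settings to turn. Take the time first. Tuesday's starting material stands at 18 % after 0.833 min, and Monday's at 26 % after 0.667 min. Read as first-order decay: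

k(Tuesday) = 2.06 min⁻¹

k(Monday) = 2.02 min⁻¹

half-life = 0.340 min

The allowed 8.0 min is far longer than that half-life, and the target in both runs stays level within the scatter from 2.00 min to 4.00 min. So I expect more time to do nothing, though no reading goes past 4.00 min.

Now turn the concentration. If every step were first-order, the percent yield would not move with c(starting material). It does move, and the mean of the level readings gives a reading of each run's selectivity, the share of the charge that ends as target:

Tuesday: 54.3 %

Monday: 47.8 %

The gap of 6.5 percentage points is larger than its own uncertainty of 1.5 points. Dividing it by the difference in charge gives the yield cost per molar, s, read from these two runs: the drop in that share for each molar added to the charge: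

s = 0.183 M⁻¹

Y = 55.3 % − s · c(starting material)

My straight line gives 54.5 %, 53.8 %, 52.5 % and 49.8 %.

The forecast says 55 %, 53.5 %, 51.5 %, 49 %, so the row falls all the way. Its form lies between linear and logarithmic, so it differs from my line. Its ground: “A more concentrated run gives a lower yield”.

The flasks give 53.7 %, 53.2 %, 52.2 %, 50.3 %, and the row falls all the way.

    starting material → target (k = 0.0190 s⁻¹)
    starting material → side product A (k = 0.0160 s⁻¹)
    starting material + target → side product B (k = 0.0120 M⁻¹ s⁻¹)

Oak ends with side product B at 5.13 % and maple with 0.736 %, and in these percentages each molecule of side product B counts as two, as it holds that many. Now put s on the row. From maple to oak it asks for a drop of 4.8 points, and the flasks show 3.4 points. From maple to alder it asks for 2 points, and the flasks show 1.5 points.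

(The readings stem from a simulated flask with constants of no real substance.)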